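Ring A, the mono-hydroxy ring, is built last: its C1–OH, C3–O-aryl and C5-alkyl groups stand 1,3,5, the pattern that a vinylketene with the chain on its inner vinyl carbon and an oxygen-substituted alkyne produce. The ether oxygen is therefore carried on C4 of ring B as an ethynyl ether, and the twelve-methylene chain ends in an α-methylene α′-diazo ketone. Irradiation and heating of this open-chain precursor at high dilution should, through Wolff rearrangement, ketene–alkyne [2+2] cycloaddition, 4π ring opening and 6π closure, form four C–C bonds of ring A and close the 20-membered ring in one operation. Cleavage of the two ring B methyl ethers then gives the target.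

Key step: step 11

Remarks on the chemistry:
- Ring A carries OH on C1, the ether oxygen on C3 and the chain on C5. Ring B carries the ether oxygen on C4, oxygen substituents on C3 and C5, and the chain on C1.
- The olefin of 6 is drawn as the Z isomer expected to predominate; its geometry does not matter because step 4 saturates it.
- Compounds 17 and 23 are racemic, and their stereocentres are erased later.
- The ynol ethers 13–20 are acid-labile and are handled without protic acid. Compounds 18 and 20 are used promptly, and 20 is kept from light.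

Step 1
Reactants: 1 syringaldehyde
Product: 2 4-(benzyloxy)-3,5-dimethoxybenzaldehyde
Conditions: BnBr, K2CO3, DMF, 60 °C
Reagents that add atoms: benzyl bromide, BrCc1ccccc1
Why: Williamson etherification of the phenoxide masks the acidic phenol for the ylide chemistry and leaves the aldehyde untouched.

Step 2
Reactants: 3 11-bromoundecan-1-ol
Product: 4 (11-hydroxyundecyl)triphenylphosphonium bromide
Conditions: PPh3, MeCN, reflux
Reagents that add atoms: triphenylphosphine, c1ccc(cc1)P(c1ccccc1)c1ccccc1
Why: SN2 quaternisation of the phosphine by the primary bromide gives the Wittig salt, and the free hydroxyl is tolerated.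

Step 3
Reactants: 4 (11-hydroxyundecyl)triphenylphosphonium bromide; 2 4-(benzyloxy)-3,5-dimethoxybenzaldehyde
Product: 6 (Z)-12-[4-(benzyloxy)-3,5-dimethoxyphenyl]dodec-11-en-1-ol, via phosphorus ylide 5 (not isolated)
Conditions: NaN(SiMe3)2 (2.1 equiv), THF, 0 °C; then 2, −78 → 20 °C; then H2O
Reagents that add atoms: none
Why: Wittig olefination of the aromatic aldehyde by the non-stabilised ylide (one equivalent of base is consumed by the hydroxyl) should join C1 of the chain to the C11 unit, mainly as the Z olefin.

Step 4
Reactants: 6 (Z)-12-[4-(benzyloxy)-3,5-dimethoxyphenyl]dodec-11-en-1-ol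
Product: 7 4-(12-hydroxydodecyl)-2,6-dimethoxyphenol
Conditions: H2 (1 atm), Pd/C, EtOAc/EtOH, 20 °C
Reagents that add atoms: none
Why: Heterogeneous catalytic hydrogenation saturates the styrenyl double bond and hydrogenolyses the benzyl ether in the same operation, freeing the ring B phenol.

Step 5
Reactants: 7 4-(12-hydroxydodecyl)-2,6-dimethoxyphenol; 8 trichloroethylene
Product: 10 12-{4-[(E)-1,2-dichloroethenyl]oxy-3,5-dimethoxyphenyl}dodecan-1-ol, via dichloroacetylene 9 (not isolated)
Conditions: K2CO3, DMF, 70 °C
Reagents that add atoms: none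
Why: Base-induced loss of HCl from 8 gives dichloroacetylene 9 at low stationary concentration, and the phenoxide (the only oxygen that carbonate ionises) adds to it anti, so the (E)-dichlorovinyl ether should form while the primary alcohol stays free; this addition–elimination is established for 2,6-disubstituted phenols.

Step 6
Reactants: 10 12-{4-[(E)-1,2-dichloroethenyl]oxy-3,5-dimethoxyphenyl}dodecan-1-ol
Product: 13 12-[4-(ethynyloxy)-3,5-dimethoxyphenyl]dodecan-1-ol, via chloroethynyl ether 11 (not isolated), via lithium acetylide 12 (not isolated)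
Conditions: n-BuLi (3.2 equiv), THF, −78 → −40 °C; then H2O
Reagents that add atoms: none
Why: After deprotonation of the alcohol, n-BuLi removes the vinylic proton, LiCl is eliminated to chloroalkyne 11, and chlorine–lithium exchange gives acetylide 12, which water protonates; this is the established elimination–exchange route from dichlorovinyl ethers to ynol ethers.

Step 7
Reactants: 13 12-[4-(ethynyloxy)-3,5-dimethoxyphenyl]dodecan-1-ol
Product: 15 2-(ethynyloxy)-5-(12-iodododecyl)-1,3-dimethoxybenzene, via mesylate 14 (not isolated)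
Conditions: MsCl, Et3N, CH2Cl2, 0 °C; then NaI, acetone, 50 °C
Reagents that add atoms: sodium iodide, [Na+].[I-]
Why: Mesylation followed by Finkelstein SN2 displacement converts the primary alcohol into the iodide under basic to neutral conditions that spare the ynol ether.

Step 8
Reactants: 15 2-(ethynyloxy)-5-(12-iodododecyl)-1,3-dimethoxybenzene; 16 diethyl (2-oxopropyl)phosphonate
Product: 17 diethyl {15-[4-(ethynyloxy)-3,5-dimethoxyphenyl]-2-oxopentadecan-3-yl}phosphonate (racemic)
Conditions: NaH, DMF, 0 °C; then 15, 55 °C
Reagents that add atoms: none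
Why: SN2 C-alkylation of the sodium salt of the β-ketophosphonate by the primary iodide in a dipolar aprotic solvent should place the chain on the carbon between phosphorus and carbonyl; the anion is too weak a base to metalate the alkyne, and the new stereocentre is racemic and is removed in step 9.

Step 9
Reactants: 17 diethyl {15-[4-(ethynyloxy)-3,5-dimethoxyphenyl]-2-oxopentadecan-3-yl}phosphonate
Product: 18 15-[4-(ethynyloxy)-3,5-dimethoxyphenyl]-3-methylidenepentadecan-2-one
Conditions: aq. CH2O, K2CO3, THF/H2O, 20 °C
Reagents that add atoms: formaldehyde, C=O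
Why: Horner–Wadsworth–Emmons olefination with formaldehyde can only give the 1,1-disubstituted olefin, so the methylene group is placed unambiguously, and the basic aqueous medium does not harm the ynol ether.

Step 10
Reactants: 18 15-[4-(ethynyloxy)-3,5-dimethoxyphenyl]-3-methylidenepentadecan-2-one
Product: 20 1-diazo-15-[4-(ethynyloxy)-3,5-dimethoxyphenyl]-3-methylidenepentadecan-2-one, via trifluoroacetyl diketone 19 (not isolated)
Conditions: LiN(SiMe3)2 (1.1 equiv), THF, −78 °C; CF3CO2CH2CF3; AcOH (1.1 equiv); then MsN3, Et3N, H2O, MeCN, 20 °C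
Reagents that add atoms: methanesulfonyl azide, CS(=O)(=O)N=[N+]=[N-]
Why: In this detrifluoroacetylative (Regitz-type deacylative) diazo transfer the kinetic enolate of the methyl group, the only enolisable position, is trifluoroacetylated, and the activated diketone 19 takes up the diazo group from the sulfonyl azide with loss of the trifluoroacetyl group; the method is established for enones, where acylation of diazomethane fails.

Step 11
Reactants: 20 1-diazo-15-[4-(ethynyloxy)-3,5-dimethoxyphenyl]-3-methylidenepentadecan-2-one
Product: 26 3^2,3^6-dimethoxy-2-oxa-1(1,3),3(1,4)-dibenzenacyclopentadecaphan-1^5-ol (ring B dimethyl ether of the target), via vinylketene 21 (not isolated), via alkylcyclobutenone 22 (not isolated), via macrocyclic cyclobutenone 23 (not isolated), via dienylketene 24 (not isolated), via cyclohexadienone 25 (not isolated)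
Conditions: hν (medium-pressure Hg lamp, Pyrex), degassed anhydrous ClCH2CH2Cl, 1 mM, 20 °C; then 80 °C
Reagents that add atoms: none
Why: Proposed new method: irradiation should expel N2 from 20 and shift the alkenyl carbon to the former diazo carbon (Wolff rearrangement) to give vinylketene 21, which either rests as cyclobutenone 22 through a reversible 4π closure that heating reopens or is captured by the tethered ethynyl ether in a ketene–alkyne [2+2] cycloaddition to give 23; thermal 4π opening of 23 to dienylketene 24, 6π electrocyclisation to dienone 25 and tautomerisation should then deliver the phenol. The closest known reaction type is the intermolecular Danheiser benzannulation in its diazo ketone variant, in which vinylketenes and alkoxy- or silyloxyalkynes give 5-substituted resorcinol monoethers, so only the tethering of the two partners is new. The 20-membered ring is closed by the intramolecular [2+2] cycloaddition (bond from the ketene α-carbon to the oxygen-bearing alkyne carbon), and ring A is closed by the 6π electrocyclisation (bond from the ketene carbon to the terminal methylene carbon) followed by enolisation. No stereocentre remains, because the single sp3 centre of 23 is racemic and is erased on ring opening. The step needs the alkyne CH carbon to bond to the ketene carbonyl carbon, which the donor oxygen of the ynol ether enforces and which places O-aryl at C3 between OH at C1 and the chain at C5. It also needs ring closure to outrun ketene dimerisation and acylation of the product phenol, which the 1 mM concentration, the slow release of 21 from the reservoir 22 and the strain-free twelve-methylene tether should secure.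

Step 12
Reactants: 26 3^2,3^6-dimethoxy-2-oxa-1(1,3),3(1,4)-dibenzenacyclopentadecaphan-1^5-ol
Product: 27 2-oxa-1(1,3),3(1,4)-dibenzenacyclopentadecaphane-1^5,3^2,3^6-triol (CNP0314249.0)
Conditions: BBr3 (6 equiv), CH2Cl2, −78 → 20 °C; then H2O
Reagents that add atoms: none
Why: In this Lewis-acid ether cleavage BBr3 coordinates to the methoxy oxygens and bromide attacks the methyl carbons, whereas the diaryl ether has no sp3 carbon to attack and should survive; hydrolysis of the aryl borates frees the phenols.

Compound list
1 | syringaldehyde (4-hydroxy-3,5-dimethoxybenzaldehyde) | COc1cc(C=O)cc(OC)c1O | starting material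
2 | 4-(benzyloxy)-3,5-dimethoxybenzaldehyde | COc1cc(C=O)cc(OC)c1OCc1ccccc1 | intermediate
3 | 11-bromoundecan-1-ol | OCCCCCCCCCCCBr | starting material
4 | (11-hydroxyundecyl)triphenylphosphonium bromide | [Br-].OCCCCCCCCCCC[P+](c1ccccc1)(c1ccccc1)c1ccccc1 | intermediate
5 | sodium 11-(triphenyl-λ5-phosphanylidene)undecan-1-olate (ylide, formed in the flask) | [Na+].[O-]CCCCCCCCCCC=P(c1ccccc1)(c1ccccc1)c1ccccc1 | intermediate
6 | (Z)-12-[4-(benzyloxy)-3,5-dimethoxyphenyl]dodec-11-en-1-ol | OCCCCCCCCCC/C=C\c1cc(OC)c(OCc2ccccc2)c(OC)c1 | intermediate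
7 | 4-(12-hydroxydodecyl)-2,6-dimethoxyphenol | OCCCCCCCCCCCCc1cc(OC)c(O)c(OC)c1 | intermediate
8 | trichloroethylene | ClC=C(Cl)Cl | starting material
9 | dichloroacetylene (formed in the flask) | ClC#CCl | intermediate
10 | 12-{4-[(E)-1,2-dichloroethenyl]oxy-3,5-dimethoxyphenyl}dodecan-1-ol | OCCCCCCCCCCCCc1cc(OC)c(O/C(Cl)=C\Cl)c(OC)c1 | intermediate
11 | lithium 12-{4-[(chloroethynyl)oxy]-3,5-dimethoxyphenyl}dodecan-1-olate (formed in the flask) | [Li+].[O-]CCCCCCCCCCCCc1cc(OC)c(OC#CCl)c(OC)c1 | intermediate
12 | dilithium salt of 13 (lithium acetylide and lithium alkoxide, formed in the flask) | [Li+].[Li+].[O-]CCCCCCCCCCCCc1cc(OC)c(OC#[C-])c(OC)c1 | intermediate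
13 | 12-[4-(ethynyloxy)-3,5-dimethoxyphenyl]dodecan-1-ol | OCCCCCCCCCCCCc1cc(OC)c(OC#C)c(OC)c1 | intermediate
14 | 12-[4-(ethynyloxy)-3,5-dimethoxyphenyl]dodecyl methanesulfonate (formed in the flask) | CS(=O)(=O)OCCCCCCCCCCCCc1cc(OC)c(OC#C)c(OC)c1 | intermediate
15 | 2-(ethynyloxy)-5-(12-iodododecyl)-1,3-dimethoxybenzene | ICCCCCCCCCCCCc1cc(OC)c(OC#C)c(OC)c1 | intermediate
16 | diethyl (2-oxopropyl)phosphonate | CC(=O)CP(=O)(OCC)OCC | starting material
17 | diethyl {15-[4-(ethynyloxy)-3,5-dimethoxyphenyl]-2-oxopentadecan-3-yl}phosphonate (racemic) | CC(=O)C(CCCCCCCCCCCCc1cc(OC)c(OC#C)c(OC)c1)P(=O)(OCC)OCC | intermediate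
18 | 15-[4-(ethynyloxy)-3,5-dimethoxyphenyl]-3-methylidenepentadecan-2-one | CC(=O)C(=C)CCCCCCCCCCCCc1cc(OC)c(OC#C)c(OC)c1 | intermediate
19 | 17-[4-(ethynyloxy)-3,5-dimethoxyphenyl]-1,1,1-trifluoro-5-methylideneheptadecane-2,4-dione (formed in the flask) | FC(F)(F)C(=O)CC(=O)C(=C)CCCCCCCCCCCCc1cc(OC)c(OC#C)c(OC)c1 | intermediate
20 | 1-diazo-15-[4-(ethynyloxy)-3,5-dimethoxyphenyl]-3-methylidenepentadecan-2-one (precursor of the key step) | [N-]=[N+]=CC(=O)C(=C)CCCCCCCCCCCCc1cc(OC)c(OC#C)c(OC)c1 | intermediate
21 | 15-[4-(ethynyloxy)-3,5-dimethoxyphenyl]-3-methylidenepentadec-1-en-1-one (vinylketene, formed in the flask) | O=C=CC(=C)CCCCCCCCCCCCc1cc(OC)c(OC#C)c(OC)c1 | intermediate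
22 | 3-{12-[4-(ethynyloxy)-3,5-dimethoxyphenyl]dodecyl}cyclobut-2-en-1-one (reservoir, formed in the flask) | O=C1C=C(CCCCCCCCCCCCc2cc(OC)c(OC#C)c(OC)c2)C1 | intermediate
23 | macrocyclic [2+2] adduct: a 3-aryloxy-4-(alk-1-en-2-yl)cyclobut-2-en-1-one whose C3 oxygen and C4 alkenyl carbon are joined through ring B and the dodecane-1,12-diyl chain (racemic at C4, formed in the flask) | O=C1C=C2Oc3c(OC)cc(CCCCCCCCCCCCC(=C)C12)cc3OC | intermediate
24 | macrocyclic dienylketene, O=C=CH–C(OAr)=CH–C(=CH2)–chain, with ketene and vinyl groups cis on the central double bond (formed in the flask) | O=C=C/C1=C\C(=C)CCCCCCCCCCCCc2cc(OC)c(O1)c(OC)c2 | intermediate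
25 | cyclohexa-2,4-dien-1-one tautomer of 26 (formed in the flask) | O=C1C=C2C=C(C1)CCCCCCCCCCCCc1cc(OC)c(O2)c(OC)c1 | intermediate
26 | 3^2,3^6-dimethoxy-2-oxa-1(1,3),3(1,4)-dibenzenacyclopentadecaphan-1^5-ol (ring B dimethyl ether of the target; product of the key step) | Oc1cc2cc(c1)Oc1c(OC)cc(cc1OC)CCCCCCCCCCCC2 | intermediate
27 | 2-oxa-1(1,3),3(1,4)-dibenzenacyclopentadecaphane-1^5,3^2,3^6-triol: 20-membered diaryl ether, ring A = 5-hydroxy-1,3-phenylene, ring B = 2,6-dihydroxy-1,4-phenylene with the ether oxygen on its C1 (C4 when counted from the chain), twelve CH2 between the rings (CNP0314249.0) | Oc1cc2cc(c1)Oc1c(O)cc(cc1O)CCCCCCCCCCCC2 | target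

Total step count: 12.
Longest linear sequence: 11 steps (steps 1 and 3–12 from syringaldehyde; equally steps 2–12 from 11-bromoundecan-1-ol).

Steps most likely to fail

Step 11 (bears the label "Proposed new method:"). What may go wrong: the ketene may be consumed by dimerisation, by traces of water or by acylation of phenol already formed before it meets the tethered alkyne, or the ynol ether may degrade under irradiation. The fallback gives up the benzannulation and uses known reactions only; it sets out from 7 and comes back to the route at 27. Copper-catalysed Ullmann O-arylation of the phenol of 7 with 1-bromo-3-iodo-5-methoxybenzene (CuI, picolinic acid, K3PO4, DMSO, 80 °C) should give 12-[4-(3-bromo-5-methoxyphenoxy)-3,5-dimethoxyphenyl]dodecan-1-ol F1; the iodide reacts before the bromide, and the primary alcohol does not compete. An Appel reaction (PPh3, I2, imidazole, CH2Cl2) should give 1-bromo-3-[4-(12-iodododecyl)-2,6-dimethoxyphenoxy]-5-methoxybenzene F2. E2 elimination with KOC(CH3)3 in THF should give 1-bromo-3-[4-(dodec-11-en-1-yl)-2,6-dimethoxyphenoxy]-5-methoxybenzene F3. Hydroboration of the terminal olefin with 9-borabicyclo[3.3.1]nonane in THF should give 9-{12-[4-(3-bromo-5-methoxyphenoxy)-3,5-dimethoxyphenyl]dodecyl}-9-borabicyclo[3.3.1]nonane F4. Without isolation, an intramolecular B-alkyl Suzuki–Miyaura coupling onto the aryl bromide (PdCl2(dppf), Cs2CO3, THF/DMF/H2O, slow addition to about 1 mM) should cyclise F4 to 1^5,3^2,3^6-trimethoxy-2-oxa-1(1,3),3(1,4)-dibenzenacyclopentadecaphane F5. BBr3 under the conditions of step 12 should then remove all three methyl groups and give 27.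

Step 10. What may go wrong: the amide base may metalate the acetylenic C–H so that trifluoroacetylation occurs on the alkyne, nucleophiles may add to the unhindered enone, or the ynol ether may be lost while the diketonate is protonated. The fallback brings in the diazo carbon by acylation of diazomethane before the methylene group exists and leaves the olefination to the end; it sets out from 15 and comes back to the route at 20, replacing steps 8 to 10. Alkylation of triethyl phosphonoacetate (NaH, DMF, 55 °C) with 15 should give ethyl 2-(diethoxyphosphoryl)-14-[4-(ethynyloxy)-3,5-dimethoxyphenyl]tetradecanoate F6. Saponification with LiOH in THF/H2O should give 2-(diethoxyphosphoryl)-14-[4-(ethynyloxy)-3,5-dimethoxyphenyl]tetradecanoic acid F7, which is kept as its lithium salt so that no free acid meets the ynol ether. Isobutyl chloroformate in THF at −15 °C should convert the salt into the mixed anhydride, 2-(diethoxyphosphoryl)-14-[4-(ethynyloxy)-3,5-dimethoxyphenyl]tetradecanoic isobutyl carbonic anhydride F8. Diazomethane in Et2O (Arndt–Eistert-type acylation) should give diethyl {1-diazo-15-[4-(ethynyloxy)-3,5-dimethoxyphenyl]-2-oxopentadecan-3-yl}phosphonate F9. Horner–Wadsworth–Emmons reaction of F9 with aqueous formaldehyde and K2CO3, as in step 9, should then give 20 directly.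

Step 8. What may go wrong: the chelated ketophosphonate anion may alkylate at carbon so slowly that elimination of HI from the iodide or O-alkylation takes over. The fallback uses the more nucleophilic acetoacetate anion and a decarboxylative methylenation in place of the olefination; it sets out from 15 and comes back to the route at 18, replacing steps 8 and 9. Alkylation of allyl acetoacetate (K2CO3, acetone, 55 °C) with 15 should give allyl 2-acetyl-14-[4-(ethynyloxy)-3,5-dimethoxyphenyl]tetradecanoate F10. Tsuji–Trost deallylation with Pd(PPh3)4 and morpholine (THF, 20 °C) should give 2-acetyl-14-[4-(ethynyloxy)-3,5-dimethoxyphenyl]tetradecanoic acid F11 as its morpholinium salt. Aqueous formaldehyde added to the same flask should bring about Mannich condensation at the doubly activated carbon and decarboxylative elimination to 18.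

Further compounds
F1 | step 11 | 12-[4-(3-bromo-5-methoxyphenoxy)-3,5-dimethoxyphenyl]dodecan-1-ol | OCCCCCCCCCCCCc1cc(OC)c(Oc2cc(Br)cc(OC)c2)c(OC)c1
F2 | step 11 | 1-bromo-3-[4-(12-iodododecyl)-2,6-dimethoxyphenoxy]-5-methoxybenzene | ICCCCCCCCCCCCc1cc(OC)c(Oc2cc(Br)cc(OC)c2)c(OC)c1
F3 | step 11 | 1-bromo-3-[4-(dodec-11-en-1-yl)-2,6-dimethoxyphenoxy]-5-methoxybenzene | C=CCCCCCCCCCCc1cc(OC)c(Oc2cc(Br)cc(OC)c2)c(OC)c1
F4 | step 11 | 9-{12-[4-(3-bromo-5-methoxyphenoxy)-3,5-dimethoxyphenyl]dodecyl}-9-borabicyclo[3.3.1]nonane | C1CC2CCCC(C1)B2CCCCCCCCCCCCc1cc(OC)c(Oc2cc(Br)cc(OC)c2)c(OC)c1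
F5 | step 11 | 1^5,3^2,3^6-trimethoxy-2-oxa-1(1,3),3(1,4)-dibenzenacyclopentadecaphane (trimethyl ether of 27) | COc1cc2cc(c1)Oc1c(OC)cc(cc1OC)CCCCCCCCCCCC2
F6 | step 10 | ethyl 2-(diethoxyphosphoryl)-14-[4-(ethynyloxy)-3,5-dimethoxyphenyl]tetradecanoate (racemic) | CCOC(=O)C(CCCCCCCCCCCCc1cc(OC)c(OC#C)c(OC)c1)P(=O)(OCC)OCC
F7 | step 10 | 2-(diethoxyphosphoryl)-14-[4-(ethynyloxy)-3,5-dimethoxyphenyl]tetradecanoic acid (racemic) | OC(=O)C(CCCCCCCCCCCCc1cc(OC)c(OC#C)c(OC)c1)P(=O)(OCC)OCC
F8 | step 10 | 2-(diethoxyphosphoryl)-14-[4-(ethynyloxy)-3,5-dimethoxyphenyl]tetradecanoic isobutyl carbonic anhydride (racemic) | CC(C)COC(=O)OC(=O)C(CCCCCCCCCCCCc1cc(OC)c(OC#C)c(OC)c1)P(=O)(OCC)OCC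
F9 | step 10 | diethyl {1-diazo-15-[4-(ethynyloxy)-3,5-dimethoxyphenyl]-2-oxopentadecan-3-yl}phosphonate (racemic) | [N-]=[N+]=CC(=O)C(CCCCCCCCCCCCc1cc(OC)c(OC#C)c(OC)c1)P(=O)(OCC)OCC
F10 | step 8 | allyl 2-acetyl-14-[4-(ethynyloxy)-3,5-dimethoxyphenyl]tetradecanoate (racemic) | CC(=O)C(CCCCCCCCCCCCc1cc(OC)c(OC#C)c(OC)c1)C(=O)OCC=C
F11 | step 8 | 2-acetyl-14-[4-(ethynyloxy)-3,5-dimethoxyphenyl]tetradecanoic acid (racemic) | CC(=O)C(CCCCCCCCCCCCc1cc(OC)c(OC#C)c(OC)c1)C(=O)O
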